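**Plan**

1. Numbering (prostanoid): C1 lactone carbonyl, C4 lactone carbinol, C5=C6 (Z), exocyclic C7=C8 (E), C9 ketone, C10=C11, C12 quaternary C–OAc, C13–C20 chain with C14=C15 (Z).
2. Enabling feature: the five-membered lactone ring (O, C1–C4) carries its carbinol carbon C4 directly on C5 of the 5Z alkene. With C5=C6 drawn as an alkyne, C4 is a propargylic alkoxide carbon 1,4 to the C1 ester, the retron for adding a C5–H terminal enyne to a C1–C4 aldehyde ester and closing O–C1.
3. Cuts, in retrosynthetic order: C5=C6 and C14=C15 back to alkynes; O-acetyl back to O-silyl; C4–C5 together with O–C1; C7=C8 (aldol condensation); C15–C16 (acetylide alkylation); C12–C13 (propargyl addition to the ketone of (S)-4-silyloxycyclopentenone).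
4. Forward order: the cyclopentene ring is bought. The chain is attached at C12, the old silyloxy carbon is oxidised to the C9 ketone, the C5–C7 enyne is condensed onto C8, and the lactone (the only ring made) closes in the key step. Acetylation and one double semi-hydrogenation finish the route.
5. Stereochemistry: C12 by substrate control (addition anti to the silyloxy group, whose carbon then becomes the C9 ketone); C4 by the chiral zinc catalyst; 7E by thermodynamically controlled elimination; 5Z and 14Z by syn hydrogenation.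

Key step: step 9

Assumption: the (S,S)-ProPhenol/Me2Zn catalyst is taken to deliver the alkynyl group to the Si face of an unbranched aliphatic aldehyde (which gives the 4R carbinol); the sense is to be checked by Mosher ester analysis of the open hydroxy ester, and the (R,R)-ligand would replace it with no other change if the opposite sense were found.

**Step 1**
Reactants: 1 (S)-4-(tert-butyldimethylsilyloxy)cyclopent-2-en-1-one; 2 3-bromoprop-1-yne (propargyl bromide)
Product: 3 (1R,4S)-4-(tert-butyldimethylsilyloxy)-1-(prop-2-yn-1-yl)cyclopent-2-en-1-ol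
Conditions: Zn dust (activated), 2 (1.5 equiv), THF, 0 °C → rt; sat. aq NH4Cl
Reagents that add atoms: none
Why: Barbier-type zinc propargylation, in which the allenylzinc bromide formed in the flask adds 1,2 to the ketone through a cyclic SE2′ transition state on the ring face anti to the silyloxy group, so that the future C12 carbinol is set with its hydroxyl cis to the silyl ether.

**Step 2**
Reactants: 3 (1R,4S)-4-(tert-butyldimethylsilyloxy)-1-(prop-2-yn-1-yl)cyclopent-2-en-1-ol; 4 1-iodopentane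
Product: 5 (1R,4S)-4-(tert-butyldimethylsilyloxy)-1-(oct-2-yn-1-yl)cyclopent-2-en-1-ol
Conditions: n-BuLi (2.2 equiv), THF, −78 → −20 °C; DMPU, 4 (1.5 equiv), −20 °C → rt; H2O
Reagents that add atoms: none
Why: SN2 alkylation of a lithium acetylide (alkoxide/acetylide dianion) with a primary iodide, in which the carbon nucleophile should react far faster than the hindered tertiary alkoxide.

**Step 3**
Reactants: 5 (1R,4S)-4-(tert-butyldimethylsilyloxy)-1-(oct-2-yn-1-yl)cyclopent-2-en-1-ol
Product: 6 (1R,4S)-1-(oct-2-yn-1-yl)cyclopent-2-ene-1,4-diol (cis-diol)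
Conditions: TBAF (1.2 equiv), THF, 0 °C → rt
Reagents that add atoms: none
Why: Fluoride-mediated silyl ether cleavage, which also makes harmless any 1,3 O→O silyl shift in the alkoxide of step 2 because both silyl isomers should give the same diol.

**Step 4**
Reactants: 6 (1R,4S)-1-(oct-2-yn-1-yl)cyclopent-2-ene-1,4-diol
Product: 7 (R)-4-hydroxy-4-(oct-2-yn-1-yl)cyclopent-2-en-1-one
Conditions: activated MnO2 (excess), CH2Cl2, rt
Reagents that add atoms: none
Why: MnO2 oxidation of an allylic alcohol, selective because only the secondary carbinol can be oxidised; it removes the stereocentre that directed step 1 and leaves C12 as the only one.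

**Step 5**
Reactants: 7 (R)-4-hydroxy-4-(oct-2-yn-1-yl)cyclopent-2-en-1-one
Product: 8 (R)-4-(tert-butyldimethylsilyloxy)-4-(oct-2-yn-1-yl)cyclopent-2-en-1-one
Conditions: TBSOTf (1.5 equiv), 2,6-lutidine (3 equiv), CH2Cl2, −78 → 0 °C
Reagents that add atoms: tert-butyldimethylsilyl trifluoromethanesulfonate, CC(C)(C)[Si](C)(C)OS(=O)(=O)C(F)(F)F
Why: Silylation of a tertiary alcohol with a silyl triflate and a hindered pyridine base, conditions under which the enone should not be enolised.

**Step 6**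
Reactants: 8 (R)-4-(tert-butyldimethylsilyloxy)-4-(oct-2-yn-1-yl)cyclopent-2-en-1-one; 9 3-(trimethylsilyl)prop-2-ynal
Product: 10 (4S)-4-(tert-butyldimethylsilyloxy)-5-[1-hydroxy-3-(trimethylsilyl)prop-2-yn-1-yl]-4-(oct-2-yn-1-yl)cyclopent-2-en-1-one (mixture of diastereomers at C5 and C1′)
Conditions: LDA (1.1 equiv), THF, −78 °C; 9 (1.3 equiv), −78 °C; sat. aq NH4Cl
Reagents that add atoms: none
Why: Aldol addition of the kinetic α′ lithium enolate (future C8) to an ynal, in which the β-silyloxy enolate should not eliminate because that would give an antiaromatic cyclopentadienone; both new stereocentres are removed in step 7.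

**Step 7**
Reactants: 10 (4S)-4-(tert-butyldimethylsilyloxy)-5-[1-hydroxy-3-(trimethylsilyl)prop-2-yn-1-yl]-4-(oct-2-yn-1-yl)cyclopent-2-en-1-one
Product: 12 (S,E)-4-(tert-butyldimethylsilyloxy)-4-(oct-2-yn-1-yl)-5-[3-(trimethylsilyl)prop-2-yn-1-ylidene]cyclopent-2-en-1-one, via aldol mesylate 11 (not isolated)
Conditions: MsCl, Et3N, CH2Cl2, −20 °C; then DBU, 0 °C → rt
Reagents that add atoms: none
Why: Mesylation followed by E1cB elimination completes the aldol condensation and should give the more stable 7E alkylidene, with the slim alkynyl group anti to the C9 carbonyl.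

**Step 8**
Reactants: 12 (S,E)-4-(tert-butyldimethylsilyloxy)-4-(oct-2-yn-1-yl)-5-[3-(trimethylsilyl)prop-2-yn-1-ylidene]cyclopent-2-en-1-one
Product: 13 (S,E)-4-(tert-butyldimethylsilyloxy)-4-(oct-2-yn-1-yl)-5-(prop-2-yn-1-ylidene)cyclopent-2-en-1-one
Conditions: TBAF (1.1 equiv), AcOH (1.2 equiv), THF, −20 → 0 °C
Reagents that add atoms: none
Why: Fluoride protodesilylation of an alkynylsilane, buffered with acetic acid so that no basic nucleophile adds to the dienynone, while the tertiary silyl ether should survive the short cold exposure.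

**Step 9**
Reactants: 13 (S,E)-4-(tert-butyldimethylsilyloxy)-4-(oct-2-yn-1-yl)-5-(prop-2-yn-1-ylidene)cyclopent-2-en-1-one; 14 methyl 4-oxobutanoate
Product: 16 (S,E)-4-(tert-butyldimethylsilyloxy)-4-(oct-2-yn-1-yl)-5-{3-[(R)-5-oxotetrahydrofuran-2-yl]prop-2-yn-1-ylidene}cyclopent-2-en-1-one, via open hydroxy ester 15 (not isolated)
Conditions: Me2Zn (1.5 equiv), (S,S)-ProPhenol (20 mol %), Ph3P=O (40 mol %), PhMe, 0 °C, 1 h; 14 (2 equiv, slow addition), 4 °C; sat. aq NH4Cl; then PPTS (cat.), CH2Cl2, rt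
Reagents that add atoms: none
Why: Me2Zn and (S,S)-ProPhenol form a dinuclear zinc complex that deprotonates the only terminal C–H (C5–H of 13) and binds the aldehyde of 14 on the neighbouring zinc, so that the alkynyl group is transferred to the carbonyl carbon and forms C4–C5; the closest known reaction type is the zinc–ProPhenol-catalysed enantioselective alkynylation of aldehydes with enynes and propiolates. The resulting γ-alkoxide, present after work-up as hydroxy ester 15, attacks the C1 methyl ester in a 5-exo-trig acyl substitution (O–C1) that PPTS completes with loss of methanol, closing the γ-lactone. C4 is the only new stereocentre and is controlled by the catalyst alone (Si-face delivery gives 4R), because C12 lies five bonds away across a rigid enyne and cannot bias it. Chemoselectivity rests on 13 having a single terminal alkyne, an inert internal C14≡C15 alkyne, no enolisable hydrogen beside the C9 ketone (C8 and C10 are sp2) and a dienone that Me2Zn should not attack without a copper or nickel catalyst. Self-aldol of the unbranched aldehyde is held back by adding 14 slowly to the preformed alkynylzinc, and the C12 silyl ether keeps any allylic ester away from the organozinc.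

**Step 10**
Reactants: 16 (S,E)-4-(tert-butyldimethylsilyloxy)-4-(oct-2-yn-1-yl)-5-{3-[(R)-5-oxotetrahydrofuran-2-yl]prop-2-yn-1-ylidene}cyclopent-2-en-1-one
Product: 17 (S,E)-4-hydroxy-4-(oct-2-yn-1-yl)-5-{3-[(R)-5-oxotetrahydrofuran-2-yl]prop-2-yn-1-ylidene}cyclopent-2-en-1-one
Conditions: 48% aq HF, MeCN, 0 °C → rt
Reagents that add atoms: none
Why: Acid fluoride cleavage of a tertiary silyl ether, which the lactone and dienone should tolerate and which should not ionise C12 because a cation there is destabilised by the two adjoining enone units.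

**Step 11**
Reactants: 17 (S,E)-4-hydroxy-4-(oct-2-yn-1-yl)-5-{3-[(R)-5-oxotetrahydrofuran-2-yl]prop-2-yn-1-ylidene}cyclopent-2-en-1-one
Product: 18 (S,E)-1-(oct-2-yn-1-yl)-4-oxo-5-{3-[(R)-5-oxotetrahydrofuran-2-yl]prop-2-yn-1-ylidene}cyclopent-2-en-1-yl acetate (5,6,14,15-tetradehydroclavulolactone I)
Conditions: Ac2O, DMAP, Et3N, CH2Cl2, rt
Reagents that add atoms: acetic anhydride, CC(=O)OC(C)=O
Why: DMAP-catalysed nucleophilic acyl transfer, the standard acetylation of hindered tertiary alcohols, run while both future Z-alkenes are still alkynes so that no alkene geometry can be scrambled by base.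

**Step 12**
Reactants: 18 (S,E)-1-(oct-2-yn-1-yl)-4-oxo-5-{3-[(R)-5-oxotetrahydrofuran-2-yl]prop-2-yn-1-ylidene}cyclopent-2-en-1-yl acetate
Product: 19 clavulolactone I, (S)-4-oxo-1-[(Z)-oct-2-en-1-yl]-5-{(1E,2Z)-3-[(R)-5-oxotetrahydrofuran-2-yl]prop-2-en-1-ylidene}cyclopent-2-en-1-yl acetate
Conditions: H2 (1 atm), Lindlar catalyst (Pb-poisoned Pd/CaCO3), quinoline, EtOAc, rt, dark; stopped after 2 equiv H2
Reagents that add atoms: none
Why: Lindlar semi-hydrogenation delivers hydrogen syn to both alkynes on the poisoned palladium surface and should give the 5Z and 14Z alkenes, with quinoline slowing reduction of the conjugated alkenes.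

**Compound list**

1 | (S)-4-(tert-butyldimethylsilyloxy)cyclopent-2-en-1-one | O=C1C=C[C@@H](O[Si](C)(C)C(C)(C)C)C1 | starting material
2 | 3-bromoprop-1-yne (propargyl bromide) | BrCC#C | starting material
3 | (1R,4S)-4-(tert-butyldimethylsilyloxy)-1-(prop-2-yn-1-yl)cyclopent-2-en-1-ol | C#CC[C@]1(O)C=C[C@@H](O[Si](C)(C)C(C)(C)C)C1 | intermediate
4 | 1-iodopentane | CCCCCI | starting material
5 | (1R,4S)-4-(tert-butyldimethylsilyloxy)-1-(oct-2-yn-1-yl)cyclopent-2-en-1-ol | CCCCCC#CC[C@]1(O)C=C[C@@H](O[Si](C)(C)C(C)(C)C)C1 | intermediate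
6 | (1R,4S)-1-(oct-2-yn-1-yl)cyclopent-2-ene-1,4-diol | CCCCCC#CC[C@]1(O)C=C[C@@H](O)C1 | intermediate
7 | (R)-4-hydroxy-4-(oct-2-yn-1-yl)cyclopent-2-en-1-one | CCCCCC#CC[C@]1(O)C=CC(=O)C1 | intermediate
8 | (R)-4-(tert-butyldimethylsilyloxy)-4-(oct-2-yn-1-yl)cyclopent-2-en-1-one | CCCCCC#CC[C@]1(O[Si](C)(C)C(C)(C)C)C=CC(=O)C1 | intermediate
9 | 3-(trimethylsilyl)prop-2-ynal | C[Si](C)(C)C#CC=O | starting material
10 | (4S)-4-(tert-butyldimethylsilyloxy)-5-[1-hydroxy-3-(trimethylsilyl)prop-2-yn-1-yl]-4-(oct-2-yn-1-yl)cyclopent-2-en-1-one (diastereomer mixture) | CCCCCC#CC[C@]1(O[Si](C)(C)C(C)(C)C)C=CC(=O)C1C(O)C#C[Si](C)(C)C | intermediate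
11 | methanesulfonate of aldol 10 at C1′ | CCCCCC#CC[C@]1(O[Si](C)(C)C(C)(C)C)C=CC(=O)C1C(OS(C)(=O)=O)C#C[Si](C)(C)C | intermediate
12 | (S,E)-4-(tert-butyldimethylsilyloxy)-4-(oct-2-yn-1-yl)-5-[3-(trimethylsilyl)prop-2-yn-1-ylidene]cyclopent-2-en-1-one | CCCCCC#CC[C@]1(O[Si](C)(C)C(C)(C)C)C=CC(=O)/C1=C/C#C[Si](C)(C)C | intermediate
13 | (S,E)-4-(tert-butyldimethylsilyloxy)-4-(oct-2-yn-1-yl)-5-(prop-2-yn-1-ylidene)cyclopent-2-en-1-one | CCCCCC#CC[C@]1(O[Si](C)(C)C(C)(C)C)C=CC(=O)/C1=C/C#C | intermediate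
14 | methyl 4-oxobutanoate | COC(=O)CCC=O | starting material
15 | methyl (4R,7E)-7-[(S)-2-(tert-butyldimethylsilyloxy)-2-(oct-2-yn-1-yl)-5-oxocyclopent-3-en-1-ylidene]-4-hydroxyhept-5-ynoate | CCCCCC#CC[C@]1(O[Si](C)(C)C(C)(C)C)C=CC(=O)/C1=C/C#C[C@H](O)CCC(=O)OC | intermediate
16 | (S,E)-4-(tert-butyldimethylsilyloxy)-4-(oct-2-yn-1-yl)-5-{3-[(R)-5-oxotetrahydrofuran-2-yl]prop-2-yn-1-ylidene}cyclopent-2-en-1-one | CCCCCC#CC[C@]1(O[Si](C)(C)C(C)(C)C)C=CC(=O)/C1=C/C#C[C@H]1CCC(=O)O1 | intermediate
17 | (S,E)-4-hydroxy-4-(oct-2-yn-1-yl)-5-{3-[(R)-5-oxotetrahydrofuran-2-yl]prop-2-yn-1-ylidene}cyclopent-2-en-1-one | CCCCCC#CC[C@]1(O)C=CC(=O)/C1=C/C#C[C@H]1CCC(=O)O1 | intermediate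
18 | (S,E)-1-(oct-2-yn-1-yl)-4-oxo-5-{3-[(R)-5-oxotetrahydrofuran-2-yl]prop-2-yn-1-ylidene}cyclopent-2-en-1-yl acetate | CCCCCC#CC[C@]1(OC(C)=O)C=CC(=O)/C1=C/C#C[C@H]1CCC(=O)O1 | intermediate
19 | clavulolactone I | CCCCC/C=C\C[C@]1(OC(C)=O)C=CC(=O)/C1=C/C=C\[C@H]1CCC(=O)O1 | target

**Step count and risks**

Total step count: 12. Longest linear sequence: 12 steps (1 → 19); compounds 2, 4, 9 and 14 are bought.

The three steps most likely to fail are steps 9, 12 and 1.

Step 9. The zinc catalyst may discriminate poorly between the faces of an unbranched, flexible aldehyde. The aldehyde may also be consumed by zinc-promoted self-aldol reaction before alkynyl transfer, and the electron-poor alkynylzinc may add sluggishly. The fallback forms the same C4–C5 bond at the ketone oxidation level and sets out from enyne 13. Palladium/copper-catalysed acylation of the terminal alkyne (acyl Sonogashira coupling) with methyl 4-chloro-4-oxobutanoate (PdCl2(PPh3)2, CuI, Et3N, THF, rt) should give the ynone keto ester F1. Noyori-type asymmetric transfer hydrogenation with RuCl(p-cymene)[(R,R)-TsDPEN] in propan-2-ol reduces alkynyl ketones much faster than a hindered cross-conjugated dienone. By analogy with other alkynyl alkyl ketones it should give the 4R hydroxy ester 15, and PPTS then closes the same O–C1 bond, rejoining the route at lactone 16.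

Step 12. The two electronically different alkynes may take up hydrogen at unequal rates, so that the conjugated triene or the ring enone is over-reduced before the slower alkyne is consumed, and the 5Z alkene may isomerise on the catalyst. The fallback sets out from alcohol 5 and carries the 14Z alkene through the route. The isolated C14≡C15 alkyne is semi-hydrogenated at once over Lindlar catalyst (only a disubstituted ring alkene competes) to the Z-octenyl silyloxy alcohol F2. The chemistry of steps 3–11 is then repeated on the Z-octenyl series: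
- fluoride desilylation to the Z-octenyl diol F3;
- MnO2 oxidation to the Z-octenyl hydroxy enone F4;
- silylation to the Z-octenyl silyloxy enone F5;
- aldol addition of 9 to the Z-octenyl aldol F6;
- mesylation to the Z-octenyl aldol mesylate F7 and elimination to the Z-octenyl silyl enynone F8;
- C-desilylation to the Z-octenyl terminal enyne F9;
- zinc-catalysed alkynylation of 14 through the Z-octenyl hydroxy ester F10 to the Z-octenyl alkynyl lactone F11;
- HF desilylation to the Z-octenyl tertiary alcohol F12 and acetylation to the Z-octenyl alkynyl acetate F13.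

A last Lindlar hydrogenation, now limited to one equivalent of hydrogen at the conjugated C5≡C6 alkyne, returns to the route at 19.

Step 1. The organozinc may transfer through its propargyl instead of its allenyl form and give the allenyl carbinol, or it may add on the face syn to the silyloxy group. The fallback sets out from enone 1 and reaches the same carbinol without an ambident nucleophile. Corey–Chaykovsky epoxidation with dimethylsulfonium methylide (Me3S+ I−, KHMDS, THF, −10 °C) should add the methylene anti to the silyloxy group and give the spiro vinyl epoxide F14. Lithium heptynilide (hept-1-yne, n-BuLi, THF/DMPU, 0 °C → rt) should then open it at the unhindered CH2 terminus. This rejoins the route at alcohol 5, with compounds 2, 3 and 4 and step 2 no longer needed.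

**Further compounds**

F1 | step 9 | methyl (E)-7-[(S)-2-(tert-butyldimethylsilyloxy)-2-(oct-2-yn-1-yl)-5-oxocyclopent-3-en-1-ylidene]-4-oxohept-5-ynoate | CCCCCC#CC[C@]1(O[Si](C)(C)C(C)(C)C)C=CC(=O)/C1=C/C#CC(=O)CCC(=O)OC
F2 | step 12 | (1R,4S)-4-(tert-butyldimethylsilyloxy)-1-[(Z)-oct-2-en-1-yl]cyclopent-2-en-1-ol | CCCCC/C=C\C[C@]1(O)C=C[C@@H](O[Si](C)(C)C(C)(C)C)C1
F3 | step 12 | (1R,4S)-1-[(Z)-oct-2-en-1-yl]cyclopent-2-ene-1,4-diol | CCCCC/C=C\C[C@]1(O)C=C[C@@H](O)C1
F4 | step 12 | (R)-4-hydroxy-4-[(Z)-oct-2-en-1-yl]cyclopent-2-en-1-one | CCCCC/C=C\C[C@]1(O)C=CC(=O)C1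
F5 | step 12 | (R)-4-(tert-butyldimethylsilyloxy)-4-[(Z)-oct-2-en-1-yl]cyclopent-2-en-1-one | CCCCC/C=C\C[C@]1(O[Si](C)(C)C(C)(C)C)C=CC(=O)C1
F6 | step 12 | (4S)-4-(tert-butyldimethylsilyloxy)-5-[1-hydroxy-3-(trimethylsilyl)prop-2-yn-1-yl]-4-[(Z)-oct-2-en-1-yl]cyclopent-2-en-1-one (diastereomer mixture) | CCCCC/C=C\C[C@]1(O[Si](C)(C)C(C)(C)C)C=CC(=O)C1C(O)C#C[Si](C)(C)C
F7 | step 12 | methanesulfonate of F6 at C1′ | CCCCC/C=C\C[C@]1(O[Si](C)(C)C(C)(C)C)C=CC(=O)C1C(OS(C)(=O)=O)C#C[Si](C)(C)C
F8 | step 12 | (S,E)-4-(tert-butyldimethylsilyloxy)-4-[(Z)-oct-2-en-1-yl]-5-[3-(trimethylsilyl)prop-2-yn-1-ylidene]cyclopent-2-en-1-one | CCCCC/C=C\C[C@]1(O[Si](C)(C)C(C)(C)C)C=CC(=O)/C1=C/C#C[Si](C)(C)C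
F9 | step 12 | (S,E)-4-(tert-butyldimethylsilyloxy)-4-[(Z)-oct-2-en-1-yl]-5-(prop-2-yn-1-ylidene)cyclopent-2-en-1-one | CCCCC/C=C\C[C@]1(O[Si](C)(C)C(C)(C)C)C=CC(=O)/C1=C/C#C
F10 | step 12 | methyl (4R,7E)-7-{(S)-2-(tert-butyldimethylsilyloxy)-2-[(Z)-oct-2-en-1-yl]-5-oxocyclopent-3-en-1-ylidene}-4-hydroxyhept-5-ynoate | CCCCC/C=C\C[C@]1(O[Si](C)(C)C(C)(C)C)C=CC(=O)/C1=C/C#C[C@H](O)CCC(=O)OC
F11 | step 12 | (S,E)-4-(tert-butyldimethylsilyloxy)-4-[(Z)-oct-2-en-1-yl]-5-{3-[(R)-5-oxotetrahydrofuran-2-yl]prop-2-yn-1-ylidene}cyclopent-2-en-1-one | CCCCC/C=C\C[C@]1(O[Si](C)(C)C(C)(C)C)C=CC(=O)/C1=C/C#C[C@H]1CCC(=O)O1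
F12 | step 12 | (S,E)-4-hydroxy-4-[(Z)-oct-2-en-1-yl]-5-{3-[(R)-5-oxotetrahydrofuran-2-yl]prop-2-yn-1-ylidene}cyclopent-2-en-1-one | CCCCC/C=C\C[C@]1(O)C=CC(=O)/C1=C/C#C[C@H]1CCC(=O)O1
F13 | step 12 | (S,E)-1-[(Z)-oct-2-en-1-yl]-4-oxo-5-{3-[(R)-5-oxotetrahydrofuran-2-yl]prop-2-yn-1-ylidene}cyclopent-2-en-1-yl acetate (5,6-didehydroclavulolactone I) | CCCCC/C=C\C[C@]1(OC(C)=O)C=CC(=O)/C1=C/C#C[C@H]1CCC(=O)O1
F14 | step 1 | (3R,6S)-6-(tert-butyldimethylsilyloxy)-1-oxaspiro[2.4]hept-4-ene | C1O[C@]12C=C[C@@H](O[Si](C)(C)C(C)(C)C)C2
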